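## Structural features

The target is a 6-oxabicyclo[3.2.1]octan-7-one: a cyclohexane (C1–C2–C3–C4–C5–C8) whose carbons C1 and C5 are spanned by the lactone bridge C7(=O)–O6, so the carbonyl carbon on C1 and the oxygen on C5 are locked cis and diaxial. Four contiguous stereocentres follow one another round the ring: C2 (methyl, R), C1 (all-carbon quaternary, R), C8 (methyl propanoate arm, R) and C5 (fully substituted, oxygen plus isopropenyl, S). The methyl group, the arm and the lactone bridge lie on one face; the isopropenyl group and the C1 side chain lie on the other. C1 also carries a two-carbon chain that ends at C3 of a furan-2(5H)-one. The fragile parts are the butenolide (base, nucleophiles, double-bond migration), the isopropenyl group, and above all the O6–C5 bond, a tertiary allylic ester of the vinyl-lactone type that can ionise under acid or with zerovalent nickel or palladium. The real difficulty is the quaternary C1 wedged between the tertiary centres C2 and C8, with C5 oxygenated on the correct face. The key step exploits the fact that C1 is a bridgehead: only a carboxyl cis to the C5 oxygen can close the bridge, so C1 can be built as a non-stereogenic malonate carbon. With that, C2–C3–C4 and the C2 methyl map onto crotonaldehyde and C5 onto the α-carbon of a methyl ketone.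

## Logic of the disconnections

23 ⇒ 21. No skeletal bond is cut; the isopropenyl group is traced back to a tertiary phenylselanyl group on the same carbon. The reason is that O6–C5 in 23 is an allylic ester that zerovalent nickel or palladium could ionise, and the alkene would compete for borane. The gain is that all organometallic steps run on a saturated, non-allylic lactone. The forward elimination must be regioselective, which is assured because C5 carries no hydrogen.

21 ⇒ 18 + 19. The bond between the CH2CH2 linker and C3 of the butenolide is cut. The butenolide is the most base-sensitive part and is best brought in late as an intact ring, which reduces the side chain to a vinyl group on C1. The forward step needs anti-Markovnikov hydroboration of a neopentyl-type vinyl group and a cross-coupling mild enough for the bromobutenolide.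

18 ⇒ 16. The C1–vinyl bond is cut and replaced by a carboxyl group. C1 then carries two carboxyl carbons, that is, it becomes a malonate carbon one stage further back. The forward decarboxylative coupling passes through a C1 radical; its configuration cannot be lost because C1 is a bridgehead.

16 ⇒ 15. The O6–C5 bond (with the C–Se bond) is cut, which reveals a gem-diacid and a tetrasubstituted exocyclic alkene. Two stereocentres (C1 and C5) and the bicycle disappear, leaving a cyclohexane with only C2 and C8 stereogenic. The forward lactonisation must attack C5 and not the exocyclic carbon, and must use the carboxyl cis to the methyl group and the arm.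

15 ⇒ 14 ⇒ 13 ⇒ 11. The acids go back to allyl esters, one methyl of the isopropylidene is cut back to an enol triflate, and the triflate goes back to an enone by 1,4-reduction. The isopropylidene thus becomes the acetylcyclohexene pattern of an aldol condensation. The forward steps must leave three esters untouched and must avoid zerovalent palladium while the allyl esters are present.

11 ⇒ 6 + 7 (key step). C1–C2 and C4=C5 are cut. C1 is a malonate nucleophile for the β-carbon of an enal (C2), and the enal carbonyl carbon (C4) is the electrophile for a ketone α-carbon (C5). The ring and the C2 stereocentre disappear, leaving an acyclic malonate with one stereocentre and a four-carbon enal. The forward step needs facial control at C2 by the catalyst, matched to C8, and the ketone must not act as an electrophile, so it is carried as a dioxolane.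

6 ⇒ 5 ⇒ 3 + 4. The ketal is removed and C1–C8 is cut, a Michael retron between the malonate and the ketone. The last stereocentre goes, leaving an achiral enone and a malonate. The forward step must be an enantioselective addition to an aliphatic acyclic enone.

3 ⇒ 1 + 2. The C=C bond of the enone is cut (Wittig retron), giving an aldehyde ester and a stabilised ylide. The forward step only needs chemoselectivity for the aldehyde over the ester.

## Other disconnections considered

Alternative 1: The isopropenyl carbon and the carbonyl carbon of the arm are rejoined, giving the keto lactone A1, in which these two carbons sit in a gem-dimethylcyclohexanone (ring A of a decalone). In the forward direction a peroxy acid would insert oxygen on the side of the fully substituted carbon (Baeyer–Villiger) to give the bis-lactone A2. Acid would then break the tertiary alkyl–oxygen bond of the new seven-membered lactone, the cation would lose a methyl proton, and esterification would give 23.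
- In favour: all four ring stereocentres are set on a rigid fused frame before any fragile group exists, and no desymmetrisation at C1 is needed. The migrating carbon is the more substituted one, as usual. The elimination can only give isopropenyl, because C5 has no hydrogen.
- Against: A1 is itself a tricycle with a bridged lactone and two quaternary stereocentres, and reaching it should take at least as many steps as the whole chosen route. A ketone flanked by a quaternary carbon reacts slowly with peracids. The cation next to the acyloxy-bearing C5 could be trapped by the neighbouring lactone oxygen or could rearrange. Only one of the two lactones in A2 may open.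
- Comparison: on structure this alternative is the better one at C1, and it is equal or better in end-game economy, since one operation releases both the alkene and the ester. On mechanism its key step forms no C–C bond and no stereocentre, whereas the chosen key step builds the ring and sets C2. On step economy the chosen plan is ahead, because it makes the carbocycle from three small achiral pieces.

Alternative 2: The C8–CH2 bond of the arm and the C1–CH2 bond of the side chain are cut, leading to the terpene-derived enoate A3. In the forward direction the copper reagent from the Grignard reagent A4 would add to C8 of A3, and the ester enolate would be alkylated at C1 by the iodide A5 to give A6; no ring closes.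
- In favour: the ring, C2, C5 and the isopropenyl group come from the chiral pool. Both new centres would be set in one flask by approach anti to the resident substituents, which is the relative configuration wanted. Both chains arrive with the correct length.
- Against: the alkylation must create the quaternary C1 between two tertiary carbons with a poorly reactive β-silyloxy iodide, and a magnesium or copper ester enolate is a weak partner for that. C5 still carries hydrogen afterwards, so the lactone requires oxidation at C5 or a detour through an isopropylidene much as in the chosen plan. The acetal must be oxidised to the ester, the silyl ether must be built into the butenolide, and a hindered methyl ester on C1 must be cleaved beside the arm ester.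
- Comparison: on the source of absolute configuration this alternative is the better one (chiral pool against two catalytic asymmetric steps). On the quaternary centre the two plans are equal in risk, both forcing a bond at a crowded carbon. On mechanism and step economy after the key step the chosen plan is ahead, because the arm stays at the ester oxidation level throughout and no C–H oxidation is needed.

Alternative 3: C5–C8 and O6–C7 are cut, leading to the acyclic bromide A7. In the forward direction divalent chromium would turn the allylic bromide into an allylchromium species that adds through its γ-carbon to the isopropenyl ketone (Nozaki–Hiyama–Kishi type), closing the carbocycle; the tertiary chromium alkoxide would then lactonise onto the cis malonate ester to give A8.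
- In favour: one operation would form the ring, C5 and C8, the tertiary C–O bond and the lactone, with the isopropenyl group already in place. No selenium mask and no enol triflate are needed, and the desymmetrisation of the malonate is intramolecular.
- Against: the relation of C5 and C8 to C2 rests on one cyclic transition state whose preference is not assured from a single remote methyl centre. The γ-adduct leaves a vinyl group on C8 that must gain a carbon and be reduced next to the isopropenyl group. The C1 ester must still become the two-carbon linker. A7 needs a quaternary malonate carrying an alkenyl group directly on C1, and the chromium is stoichiometric.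
- Comparison: on convergence at C5 this alternative is the better one. On the principle of desymmetrisation the plans are equal, since both rely on the cis carboxyl reaching C5. On stereochemical predictability and on the late homologation of the arm the chosen plan is ahead, as it sets C8 and C2 in separate catalyst-controlled steps and delivers the arm at its final oxidation level.

Key step: step 4

Remarks on the chemistry.
- Numbering: the annulation product is a 3-acetylcyclohex-3-ene-1,1-dicarboxylate, because the acetyl-bearing ring carbon (C5 of the target) is bonded to the arm-bearing carbon (C8). A 4-acetyl locant would describe a different constitution and is not used.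
- Precursor design: the keto malonate 5 enters the annulation as its dioxolane 6. With a free ketone, the enamine formed after the conjugate addition could close a six-membered ring on the ketone carbonyl through C3 and give a cyclohexenecarbaldehyde instead of the acetylcyclohexene.
- Assumption: 9-amino-9-deoxy-epi-quinidine is taken to deliver the malonate to the Si face of C4 of 3. If the sense on this substrate were the opposite, the quinine-derived pseudo-enantiomer would be used and nothing else would change.

## Steps

Step 1
Reactants: 1 methyl 4-oxobutanoate; 2 1-(triphenylphosphoranylidene)propan-2-one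
Product: 3 methyl (4E)-6-oxohept-4-enoate
Conditions: CH2Cl2, rt
Reagents that add atoms: none
Why: Wittig olefination with a carbonyl-stabilised ylide; the aldehyde reacts, the methyl ester does not, and stabilised ylides give the E-enone.

Step 2
Reactants: 3 methyl (4E)-6-oxohept-4-enoate; 4 diallyl malonate
Product: 5 diallyl 2-[(4S)-7-methoxy-2,7-dioxoheptan-4-yl]propanedioate
Conditions: 9-amino-9-deoxy-epi-quinidine (20 mol%), PhCO2H (40 mol%), 4 (2 equiv), THF, rt
Reagents that add atoms: none
Why: Iminium-type asymmetric Michael addition of a malonate to an acyclic aliphatic enone under a cinchona-derived primary amine with an acid co-catalyst; attack on the Si face of C4 of the chiral iminium ion gives the S centre that becomes C8. The centre is β to the ketone and cannot epimerise by enolisation; any shortfall in enantiopurity becomes a separable diastereomer after step 4.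

Step 3
Reactants: 5 diallyl 2-[(4S)-7-methoxy-2,7-dioxoheptan-4-yl]propanedioate
Product: 6 diallyl 2-[(2S)-5-methoxy-1-(2-methyl-1,3-dioxolan-2-yl)-5-oxopentan-2-yl]propanedioate
Conditions: (TMSOCH2)2 (1.5 equiv), TMSOTf (5 mol%), CH2Cl2, −78 → −20 °C; pyridine quench
Reagents that add atoms: 1,2-bis(trimethylsilyloxy)ethane, C[Si](C)(C)OCCO[Si](C)(C)C
Why: Aprotic ketalisation with the bis-silyl ether of the diol under catalytic silyl triflate; at low temperature, without free diol or water, the three esters should not transesterify and no retro-Michael cleavage can start. The dioxolane removes the ketone as an electrophile for step 4.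

Step 4
Reactants: 6 diallyl 2-[(2S)-5-methoxy-1-(2-methyl-1,3-dioxolan-2-yl)-5-oxopentan-2-yl]propanedioate; 7 (E)-but-2-enal
Product: 11 diallyl (2S,6R)-3-acetyl-2-(3-methoxy-3-oxopropyl)-6-methylcyclohex-3-ene-1,1-dicarboxylate, via ketal aldehyde 8 (not isolated), via keto aldehyde 9 (not isolated), via aldol 10 (not isolated)
Conditions: 7 (3 equiv), (S)-2-{bis[3,5-bis(trifluoromethyl)phenyl](trimethylsilyloxy)methyl}pyrrolidine (20 mol%), LiOAc (20 mol%), CH2Cl2/i-PrOH, 0 °C → rt; evaporate; p-TsOH·H2O (1.2 equiv), THF/H2O, 40 °C; then toluene, 70 °C
Reagents that add atoms: water, O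
Why: The amine and 7 form an E-configured, s-trans iminium ion; the tertiary malonate C–H of 6, activated by the acetate base, adds to its β-carbon from the face away from the diaryl(silyloxy)methyl group, which forms C1–C2 and sets C2 as R under catalyst control, and hydrolysis of the resulting enamine releases 8. The closest known reaction type is the diarylprolinol-silyl-ether-catalysed Michael addition of malonates, 2-alkylmalonates included, to enals, joined to an acid-promoted aldol condensation as in amine-catalysed (3+3) annulations of bis-nucleophiles. While the amine is active the ketone is a dioxolane, so the enamine cannot close a ring on it through C3. Aqueous p-TsOH then protonates the amine, unmasks the ketone (9) and lets its more substituted enol, at C5, attack the aldehyde carbon C4 in a 6-(enolexo)-exo-trig closure (10); loss of water gives the conjugated enone 11. Closure from the methyl side of the ketone would need an eight-membered ring, so ring size secures the regiochemistry. C1 carries two identical esters and needs no control, and C8 (β to the ketone) and C2 (β to the aldehyde) cannot epimerise by enolisation. The selectivity the step needs is the cis relation of methyl and arm: it comes from matching the S catalyst with the S centre of 6, and material of the wrong series from either source is a diastereomer of 11 that chromatography should remove.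

Step 5
Reactants: 11 diallyl (2S,6R)-3-acetyl-2-(3-methoxy-3-oxopropyl)-6-methylcyclohex-3-ene-1,1-dicarboxylate
Product: 13 diallyl (2S,6R)-2-(3-methoxy-3-oxopropyl)-6-methyl-3-{1-[(trifluoromethanesulfonyl)oxy]ethylidene}cyclohexane-1,1-dicarboxylate (E/Z mixture), via silyl enol ether 12 (not isolated)
Conditions: [(Ph3P)CuH]6 (1 mol%), PhMe2SiH (1.3 equiv), toluene, rt; evaporate; CsF (2.5 equiv), PhNTf2 (1.3 equiv), DME, rt
Reagents that add atoms: N-phenylbis(trifluoromethanesulfonimide), O=S(=O)(N(c1ccccc1)S(=O)(=O)C(F)(F)F)C(F)(F)F
Why: Copper-hydride 1,4-hydrosilylation puts hydride on C4 only and leaves esters and isolated alkenes alone, giving the regiodefined tetrasubstituted silyl enol ether 12; fluoride then frees the caesium enolate, which the triflimide sulfonylates on oxygen. No stereocentre is formed, and both enol geometries lead to the same isopropylidene.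

Step 6
Reactants: 13 diallyl (2S,6R)-2-(3-methoxy-3-oxopropyl)-6-methyl-3-{1-[(trifluoromethanesulfonyl)oxy]ethylidene}cyclohexane-1,1-dicarboxylate
Product: 14 diallyl (2S,6R)-2-(3-methoxy-3-oxopropyl)-6-methyl-3-(propan-2-ylidene)cyclohexane-1,1-dicarboxylate
Conditions: MeMgBr (1.5 equiv), Fe(acac)3 (10 mol%), THF/NMP, −30 °C
Reagents that add atoms: methylmagnesium bromide, C[Mg]Br
Why: Iron-catalysed cross-coupling of an alkenyl triflate with a methyl Grignard reagent; at low temperature the coupling should outrun addition to the esters, and avoiding zerovalent palladium keeps the allyl esters intact.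

Step 7
Reactants: 14 diallyl (2S,6R)-2-(3-methoxy-3-oxopropyl)-6-methyl-3-(propan-2-ylidene)cyclohexane-1,1-dicarboxylate
Product: 15 (2S,6R)-2-(3-methoxy-3-oxopropyl)-6-methyl-3-(propan-2-ylidene)cyclohexane-1,1-dicarboxylic acid
Conditions: Pd(PPh3)4 (5 mol%), morpholine (6 equiv), THF, rt; cold aq. KHSO4
Reagents that add atoms: none
Why: Deallylation through π-allylpalladium complexes formed from zerovalent palladium and trapped by morpholine (Tsuji–Trost type); the methyl ester and the tetrasubstituted alkene are inert. A cold, weak-acid work-up avoids protolactonisation and decarboxylation of the malonic acid.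

Step 8
Reactants: 15 (2S,6R)-2-(3-methoxy-3-oxopropyl)-6-methyl-3-(propan-2-ylidene)cyclohexane-1,1-dicarboxylic acid
Product: 16 (1R,2R,5S,8R)-8-(3-methoxy-3-oxopropyl)-2-methyl-7-oxo-5-[2-(phenylselanyl)propan-2-yl]-6-oxabicyclo[3.2.1]octane-1-carboxylic acid
Conditions: PhSeCl (1.1 equiv), CH2Cl2, −78 → 0 °C
Reagents that add atoms: benzeneselenenyl chloride, Cl[Se]c1ccccc1
Why: Selenolactonisation: the seleniranium ion on the tetrasubstituted alkene forms reversibly and is opened at C5 by 5-exo attack of the axial carboxyl, which in the chair with methyl and arm equatorial is the one cis to both, so C1 (R) and C5 (S) are set together. Closure by the other carboxyl would force methyl and arm 1,3-diaxial, and attack at the exocyclic carbon would need a six-membered bridged lactone from a poorly aligned carboxyl. Selenium is kept as a mask for the isopropenyl group so that no allylic ester is present in steps 9 and 10.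

Step 9
Reactants: 16 (1R,2R,5S,8R)-8-(3-methoxy-3-oxopropyl)-2-methyl-7-oxo-5-[2-(phenylselanyl)propan-2-yl]-6-oxabicyclo[3.2.1]octane-1-carboxylic acid
Product: 18 methyl 3-{(1R,2R,5S,8R)-1-ethenyl-2-methyl-7-oxo-5-[2-(phenylselanyl)propan-2-yl]-6-oxabicyclo[3.2.1]octan-8-yl}propanoate, via redox-active ester 17 (not isolated)
Conditions: N-hydroxytetrachlorophthalimide, N,N'-diisopropylcarbodiimide, CH2Cl2, rt; evaporate; Ni(acac)2 (10 mol%), 2,2′-bipyridine (10 mol%), CH2=CHZnCl (from CH2=CHMgBr and ZnCl2, 2.5 equiv), THF/DMF, rt
Reagents that add atoms: vinylmagnesium bromide, C=C[Mg]Br (used as chloro(ethenyl)zinc, C=C[Zn]Cl, made in the flask with ZnCl2)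
Why: Nickel-catalysed decarboxylative alkenylation of a redox-active ester: electron transfer to 17 releases CO2 and the C1 radical, which a vinylnickel species captures and couples. C1 is a bridgehead, so the new bond can only form where the carboxyl stood and the configuration is retained. The organozinc reagent tolerates the lactone and the methyl ester.

Step 10
Reactants: 18 methyl 3-{(1R,2R,5S,8R)-1-ethenyl-2-methyl-7-oxo-5-[2-(phenylselanyl)propan-2-yl]-6-oxabicyclo[3.2.1]octan-8-yl}propanoate; 19 3-bromofuran-2(5H)-one
Product: 21 methyl 3-{(1R,2R,5S,8R)-2-methyl-7-oxo-1-[2-(2-oxo-2,5-dihydrofuran-3-yl)ethyl]-5-[2-(phenylselanyl)propan-2-yl]-6-oxabicyclo[3.2.1]octan-8-yl}propanoate, via alkylborane 20 (not isolated)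
Conditions: 9-borabicyclo[3.3.1]nonane (1.5 equiv), THF, 0 °C → rt; then 19 (1.5 equiv), PdCl2(dppf) (5 mol%), AsPh3 (10 mol%), Cs2CO3 (2 equiv), DMF/H2O, rt
Reagents that add atoms: none
Why: Anti-Markovnikov hydroboration of the only alkene in 18, then B-alkyl Suzuki–Miyaura coupling with the α-bromobutenolide; carbonate in wet DMF at room temperature with AsPh3 should be mild enough for the butenolide. With the isopropenyl group still masked there is no second alkene for the borane and no allylic C–O bond for zerovalent palladium.

Step 11
Reactants: 21 methyl 3-{(1R,2R,5S,8R)-2-methyl-7-oxo-1-[2-(2-oxo-2,5-dihydrofuran-3-yl)ethyl]-5-[2-(phenylselanyl)propan-2-yl]-6-oxabicyclo[3.2.1]octan-8-yl}propanoate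
Product: 23 methyl 3-{(1R,2R,5S,8R)-2-methyl-7-oxo-1-[2-(2-oxo-2,5-dihydrofuran-3-yl)ethyl]-5-(prop-1-en-2-yl)-6-oxabicyclo[3.2.1]octan-8-yl}propanoate, via selenoxide 22 (not isolated)
Conditions: NaIO4 (3 equiv), NaHCO3, THF/H2O, 0 °C → rt
Reagents that add atoms: none
Why: Oxidation of the selenide to the selenoxide and syn-elimination at room temperature; C5 bears no hydrogen, so only a methyl hydrogen can be lost and the isopropenyl group is the only possible alkene. Periodate should not touch the butenolide, the lactone or the ester.

## Compound list

1 | methyl 4-oxobutanoate | COC(=O)CCC=O | starting material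
2 | 1-(triphenylphosphoranylidene)propan-2-one | CC(=O)C=P(c1ccccc1)(c1ccccc1)c1ccccc1 | starting material
3 | methyl (4E)-6-oxohept-4-enoate | COC(=O)CC/C=C/C(C)=O | intermediate
4 | diallyl malonate (di(prop-2-en-1-yl) propanedioate) | C=CCOC(=O)CC(=O)OCC=C | starting material
5 | diallyl 2-[(4S)-7-methoxy-2,7-dioxoheptan-4-yl]propanedioate | CC(=O)C[C@H](CCC(=O)OC)C(C(=O)OCC=C)C(=O)OCC=C | intermediate
6 | diallyl 2-[(2S)-5-methoxy-1-(2-methyl-1,3-dioxolan-2-yl)-5-oxopentan-2-yl]propanedioate | CC1(C[C@H](CCC(=O)OC)C(C(=O)OCC=C)C(=O)OCC=C)OCCO1 | intermediate
7 | (E)-but-2-enal (crotonaldehyde) | C/C=C/C=O | starting material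
8 | diallyl 2-[(2S)-5-methoxy-1-(2-methyl-1,3-dioxolan-2-yl)-5-oxopentan-2-yl]-2-[(2R)-4-oxobutan-2-yl]propanedioate | O=CC[C@@H](C)C(C(=O)OCC=C)(C(=O)OCC=C)[C@@H](CCC(=O)OC)CC1(C)OCCO1 | intermediate (not isolated)
9 | diallyl 2-[(4S)-7-methoxy-2,7-dioxoheptan-4-yl]-2-[(2R)-4-oxobutan-2-yl]propanedioate | O=CC[C@@H](C)C(C(=O)OCC=C)(C(=O)OCC=C)[C@@H](CCC(=O)OC)CC(C)=O | intermediate (not isolated)
10 | diallyl (2S,6R)-3-acetyl-4-hydroxy-2-(3-methoxy-3-oxopropyl)-6-methylcyclohexane-1,1-dicarboxylate (mixture at C3 and C4) | CC(=O)C1C(O)C[C@@H](C)C(C(=O)OCC=C)(C(=O)OCC=C)[C@H]1CCC(=O)OC | intermediate (not isolated)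
11 | diallyl (2S,6R)-3-acetyl-2-(3-methoxy-3-oxopropyl)-6-methylcyclohex-3-ene-1,1-dicarboxylate | CC(=O)C1=CC[C@@H](C)C(C(=O)OCC=C)(C(=O)OCC=C)[C@H]1CCC(=O)OC | intermediate
12 | diallyl (2S,6R)-3-{1-[dimethyl(phenyl)silyloxy]ethylidene}-2-(3-methoxy-3-oxopropyl)-6-methylcyclohexane-1,1-dicarboxylate (E/Z mixture) | CC(O[Si](C)(C)c1ccccc1)=C1CC[C@@H](C)C(C(=O)OCC=C)(C(=O)OCC=C)[C@H]1CCC(=O)OC | intermediate (not isolated)
13 | diallyl (2S,6R)-2-(3-methoxy-3-oxopropyl)-6-methyl-3-{1-[(trifluoromethanesulfonyl)oxy]ethylidene}cyclohexane-1,1-dicarboxylate (E/Z mixture) | CC(OS(=O)(=O)C(F)(F)F)=C1CC[C@@H](C)C(C(=O)OCC=C)(C(=O)OCC=C)[C@H]1CCC(=O)OC | intermediate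
14 | diallyl (2S,6R)-2-(3-methoxy-3-oxopropyl)-6-methyl-3-(propan-2-ylidene)cyclohexane-1,1-dicarboxylate | CC(C)=C1CC[C@@H](C)C(C(=O)OCC=C)(C(=O)OCC=C)[C@H]1CCC(=O)OC | intermediate
15 | (2S,6R)-2-(3-methoxy-3-oxopropyl)-6-methyl-3-(propan-2-ylidene)cyclohexane-1,1-dicarboxylic acid | CC(C)=C1CC[C@@H](C)C(C(=O)O)(C(=O)O)[C@H]1CCC(=O)OC | intermediate
16 | (1R,2R,5S,8R)-8-(3-methoxy-3-oxopropyl)-2-methyl-7-oxo-5-[2-(phenylselanyl)propan-2-yl]-6-oxabicyclo[3.2.1]octane-1-carboxylic acid | CC(C)([Se]c1ccccc1)[C@@]12CC[C@@H](C)[C@@](C(=O)O)(C(=O)O1)[C@H]2CCC(=O)OC | intermediate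
17 | 4,5,6,7-tetrachloro-1,3-dioxoisoindolin-2-yl (1S,2R,5S,8R)-8-(3-methoxy-3-oxopropyl)-2-methyl-7-oxo-5-[2-(phenylselanyl)propan-2-yl]-6-oxabicyclo[3.2.1]octane-1-carboxylate | CC(C)([Se]c1ccccc1)[C@@]12CC[C@@H](C)[C@@](C(=O)ON3C(=O)c4c(Cl)c(Cl)c(Cl)c(Cl)c4C3=O)(C(=O)O1)[C@H]2CCC(=O)OC | intermediate (not isolated)
18 | methyl 3-{(1R,2R,5S,8R)-1-ethenyl-2-methyl-7-oxo-5-[2-(phenylselanyl)propan-2-yl]-6-oxabicyclo[3.2.1]octan-8-yl}propanoate | CC(C)([Se]c1ccccc1)[C@@]12CC[C@@H](C)[C@@](C=C)(C(=O)O1)[C@H]2CCC(=O)OC | intermediate
19 | 3-bromofuran-2(5H)-one | O=C1OCC=C1Br | starting material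
20 | methyl 3-{(1R,2R,5S,8R)-1-[2-(9-borabicyclo[3.3.1]nonan-9-yl)ethyl]-2-methyl-7-oxo-5-[2-(phenylselanyl)propan-2-yl]-6-oxabicyclo[3.2.1]octan-8-yl}propanoate | CC(C)([Se]c1ccccc1)[C@@]12CC[C@@H](C)[C@@](CCB3C4CCCC3CCC4)(C(=O)O1)[C@H]2CCC(=O)OC | intermediate (not isolated)
21 | methyl 3-{(1R,2R,5S,8R)-2-methyl-7-oxo-1-[2-(2-oxo-2,5-dihydrofuran-3-yl)ethyl]-5-[2-(phenylselanyl)propan-2-yl]-6-oxabicyclo[3.2.1]octan-8-yl}propanoate | CC(C)([Se]c1ccccc1)[C@@]12CC[C@@H](C)[C@@](CCC3=CCOC3=O)(C(=O)O1)[C@H]2CCC(=O)OC | intermediate
22 | methyl 3-{(1R,2R,5S,8R)-5-[2-(benzeneseleninyl)propan-2-yl]-2-methyl-7-oxo-1-[2-(2-oxo-2,5-dihydrofuran-3-yl)ethyl]-6-oxabicyclo[3.2.1]octan-8-yl}propanoate (mixture at selenium) | CC(C)([Se](=O)c1ccccc1)[C@@]12CC[C@@H](C)[C@@](CCC3=CCOC3=O)(C(=O)O1)[C@H]2CCC(=O)OC | intermediate (not isolated)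
23 | methyl 3-{(1R,2R,5S,8R)-2-methyl-7-oxo-1-[2-(2-oxo-2,5-dihydrofuran-3-yl)ethyl]-5-(prop-1-en-2-yl)-6-oxabicyclo[3.2.1]octan-8-yl}propanoate | C=C(C)[C@@]12CC[C@@H](C)[C@@](CCC3=CCOC3=O)(C(=O)O1)[C@H]2CCC(=O)OC | target

## Step count and least certain steps

Total: 11 steps. Longest linear sequence: 11 steps, from 1 to 23; compounds 2, 4, 7 and 19 enter as purchased materials.

Step 4 (key step). The conjugate addition may be too slow at the α-branched malonate C–H, so that self-condensation of 7 or an unselective base-mediated background addition takes over. The congestion at the forming quaternary centre may also make the addition reversible, and in the acid stage dehydration may lag behind ketal cleavage.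
Fallback: from 6, base-catalysed conjugate addition (catalytic DBU, MeCN, 0 °C) to but-2-ynal, whose sp carbon is far less hindered, should give the β-methyl enal F1 as an E/Z mixture. Iminium-catalysed transfer hydrogenation with a Hantzsch ester and the enantiomer of 5-benzyl-2-tert-butyl-3-methylimidazolidin-4-one trifluoroacetate that gives the 2R centre then sets C2 by hydride delivery and converges both alkene isomers. This returns to the route at 8, which is taken through the acid stage of step 4 to 11.

Step 9. Activation of the neopentyl-type acid may be sluggish. The bridgehead radical may be reduced, or may abstract the phenylselanyl group from a second molecule, faster than nickel captures it at so crowded a carbon.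
Fallback: from 16, neutral conversion with 1-chloro-N,N,2-trimethylprop-1-en-1-amine gives the acid chloride F3, reduction with LiAlH(OtBu)3 at −78 °C gives the aldehyde F4, and Wittig methylenation with methylidenetriphenylphosphorane keeps the carboxyl carbon as the inner vinyl carbon. This returns to the route at 18.

Step 10. Transmetallation from boron may be slow next to the quaternary centre, the selenide may bind palladium, and aqueous base may open the butenolide ring or shift its double bond before or after coupling.
Fallback: from 20, oxidation of the C–B bonds with trimethylamine N-oxide (which should spare the selenide) gives the primary alcohol F5. Iodination (PPh3, I2, imidazole) gives the iodide F6, zinc insertion (Zn, LiCl, THF) gives the alkylzinc iodide F7, and base-free Negishi coupling with 19 (Pd(OAc)2, 2-dicyclohexylphosphino-2′,6′-dimethoxybiphenyl, THF, rt) returns to the route at 21.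

Step 5. The hydrosilylation may stall at the hindered enone, and the caesium enolate may be acylated on carbon by the neighbouring ester or protonated before sulfonylation on oxygen.
Fallback: from 11, Wittig methylenation of the acetyl group gives the diene F2. 1,4-Hydrogenation under H2 with Cr(CO)3(naphthalene) as catalyst, which adds hydrogen across the ends of an s-cis diene, should move the double bond into the exocyclic position and returns to the route at 14.

## Further compounds

F1 | step 4 | diallyl 2-[(2S)-5-methoxy-1-(2-methyl-1,3-dioxolan-2-yl)-5-oxopentan-2-yl]-2-(4-oxobut-2-en-2-yl)propanedioate (E/Z mixture) | O=CC=C(C)C(C(=O)OCC=C)(C(=O)OCC=C)[C@@H](CCC(=O)OC)CC1(C)OCCO1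
F2 | step 5 | diallyl (2S,6R)-2-(3-methoxy-3-oxopropyl)-6-methyl-3-(prop-1-en-2-yl)cyclohex-3-ene-1,1-dicarboxylate | C=C(C)C1=CC[C@@H](C)C(C(=O)OCC=C)(C(=O)OCC=C)[C@H]1CCC(=O)OC
F3 | step 9 | methyl 3-{(1S,2R,5S,8R)-1-(chlorocarbonyl)-2-methyl-7-oxo-5-[2-(phenylselanyl)propan-2-yl]-6-oxabicyclo[3.2.1]octan-8-yl}propanoate | CC(C)([Se]c1ccccc1)[C@@]12CC[C@@H](C)[C@@](C(Cl)=O)(C(=O)O1)[C@H]2CCC(=O)OC
F4 | step 9 | methyl 3-{(1R,2R,5S,8R)-1-formyl-2-methyl-7-oxo-5-[2-(phenylselanyl)propan-2-yl]-6-oxabicyclo[3.2.1]octan-8-yl}propanoate | CC(C)([Se]c1ccccc1)[C@@]12CC[C@@H](C)[C@@](C=O)(C(=O)O1)[C@H]2CCC(=O)OC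
F5 | step 10 | methyl 3-{(1R,2R,5S,8R)-1-(2-hydroxyethyl)-2-methyl-7-oxo-5-[2-(phenylselanyl)propan-2-yl]-6-oxabicyclo[3.2.1]octan-8-yl}propanoate | CC(C)([Se]c1ccccc1)[C@@]12CC[C@@H](C)[C@@](CCO)(C(=O)O1)[C@H]2CCC(=O)OC
F6 | step 10 | methyl 3-{(1R,2R,5S,8R)-1-(2-iodoethyl)-2-methyl-7-oxo-5-[2-(phenylselanyl)propan-2-yl]-6-oxabicyclo[3.2.1]octan-8-yl}propanoate | CC(C)([Se]c1ccccc1)[C@@]12CC[C@@H](C)[C@@](CCI)(C(=O)O1)[C@H]2CCC(=O)OC
F7 | step 10 | {2-[(1R,2R,5S,8R)-8-(3-methoxy-3-oxopropyl)-2-methyl-7-oxo-5-[2-(phenylselanyl)propan-2-yl]-6-oxabicyclo[3.2.1]octan-1-yl]ethyl}zinc iodide | CC(C)([Se]c1ccccc1)[C@@]12CC[C@@H](C)[C@@](CC[Zn]I)(C(=O)O1)[C@H]2CCC(=O)OC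
A1 | alternative 1 | tricyclic keto lactone: the target skeleton with the isopropenyl carbon and the arm carbonyl joined as a gem-dimethylcyclohexanone | CC3(C)[C@@]12CC[C@@H](C)[C@@](CCC4=CCOC4=O)(C(=O)O1)[C@H]2CCC3=O
A2 | alternative 1 | ring-expanded bis-lactone with a seven-membered lactone on the gem-dimethyl carbon | CC3(C)[C@@]12CC[C@@H](C)[C@@](CCC4=CCOC4=O)(C(=O)O1)[C@H]2CCC(=O)O3
A3 | alternative 2 | methyl (3R,6R)-6-methyl-3-(prop-1-en-2-yl)cyclohex-1-ene-1-carboxylate | C=C(C)[C@@H]1CC[C@@H](C)C(C(=O)OC)=C1
A4 | alternative 2 | [2-(1,3-dioxolan-2-yl)ethyl]magnesium bromide | Br[Mg]CCC1OCCO1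
A5 | alternative 2 | tert-butyl(2-iodoethoxy)dimethylsilane | CC(C)(C)[Si](C)(C)OCCI
A6 | alternative 2 | methyl (1R,2S,3R,6R)-1-{2-[tert-butyl(dimethyl)silyl]oxyethyl}-2-[2-(1,3-dioxolan-2-yl)ethyl]-6-methyl-3-(prop-1-en-2-yl)cyclohexane-1-carboxylate | C=C(C)[C@@H]1CC[C@@H](C)[C@@](CCO[Si](C)(C)C(C)(C)C)(C(=O)OC)[C@H]1CCC2OCCO2
A7 | alternative 3 | dimethyl 2-[(1E)-3-bromoprop-1-en-1-yl]-2-[(2R)-6-methyl-5-oxohept-6-en-2-yl]propanedioate | C=C(C)C(=O)CC[C@@H](C)C(C(=O)OC)(C(=O)OC)/C=C/CBr
A8 | alternative 3 | methyl (1R,2R,5S,8R)-8-ethenyl-2-methyl-7-oxo-5-(prop-1-en-2-yl)-6-oxabicyclo[3.2.1]octane-1-carboxylate | C=C(C)[C@@]12CC[C@@H](C)[C@@](C(=O)OC)(C(=O)O1)[C@H]2C=C
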